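Retrosynthesis: after removal of five benzyl ethers, the pyran ring of the isoflavan (unit 2; pyran ring E, resorcinol ring F, attached through C3 to the central arene, ring D) is cut at O1–C2 and C3–C4 into an ortho-quinone methide of ring F and the enamine of an arylacetaldehyde; the same two cuts on the pyran ring B of the 3,4-diaryl chroman (unit 1; resorcinol ring A) leave an aryl-substituted ortho-quinone methide, a second arylacetaldehyde and ring D as a bromo benzaldehyde.
Enabling feature: in each pyran ring O1 is a phenol oxygen ortho to the benzylic carbon C4 on the fused resorcinol ring (the ortho-quinone methide retron), and C2 is an O–CH2 next to the aryl-bearing C3, i.e. the carbonyl carbon and alpha-carbon of ArCH2CHO once C2 is raised to the lactol level.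
Forward: the ring D aldehyde (bromine as a silent handle) is joined to lithiated ring A and turned into a benzhydryl sulfone; a first aminocatalytic [4+2] with the catechol-ring arylacetaldehyde builds ring B; the bromide then becomes a CH2CHO arm (Suzuki–Miyaura, hydrolysis) and a second [4+2] with the quinone methide of ring F builds ring E as the last skeletal bond-forming event; each lactol is deoxygenated with Et3SiH and hydrogenolysis ends the route.
Stereochemistry: one enantiomer of one amine catalyst, (R)-2-[diphenyl(trimethylsilyloxy)methyl]pyrrolidine, sets C3 of both chromans (R) by shielding one enamine face; C4 of unit 1 (S, trans to C3) follows from the open Michael-type transition state and is also the more stable arrangement; the lactol C2 centres are erased.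
Protecting groups: the five free phenols travel as benzyl ethers; both methyl ethers are fixed early, the one on ring D by chelation-controlled differentiation of the two oxygens ortho and para to the formyl group.

Key step: step 15

Assumption: 5-(benzyloxy)-2-bromophenol is taken as a catalogue compound (otherwise one step from 4-bromoresorcinol and benzyl bromide); lactols are carried as mixtures of C2 anomers, which is of no consequence.

Step 1
Reactants: 1 2-bromo-4,6-dimethoxybenzaldehyde
Product: 2 2-bromo-4,6-dihydroxybenzaldehyde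
Conditions: BBr3 (3.5 equiv), CH2Cl2, −78 °C to rt; H2O
Reagents that add atoms: none
Why: Lewis-acid cleavage of both aryl methyl ethers (BBr3 demethylation) should expose two phenols that the neighbouring formyl group can tell apart in step 2.

Step 2
Reactants: 2 2-bromo-4,6-dihydroxybenzaldehyde
Product: 3 4-(benzyloxy)-2-bromo-6-hydroxybenzaldehyde
Conditions: BnBr (1.05 equiv), K2CO3 (1.1 equiv), acetone, rt
Reagents that add atoms: benzyl bromide, BrCc1ccccc1
Why: Williamson etherification should occur at the para hydroxyl only, because the ortho hydroxyl is held in a hydrogen bond to the aldehyde and is the poorer nucleophile under mild base (the usual selectivity of 2,4-dihydroxybenzaldehydes).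

Step 3
Reactants: 3 4-(benzyloxy)-2-bromo-6-hydroxybenzaldehyde
Product: 4 4-(benzyloxy)-2-bromo-6-methoxybenzaldehyde
Conditions: MeI, K2CO3, DMF, 40 °C
Reagents that add atoms: iodomethane, CI
Why: Williamson methylation of the remaining chelated phenol under more forcing conditions fixes the methyl ether that ends up ortho to C4 of unit 1.

Step 4
Reactants: 4 4-(benzyloxy)-2-bromo-6-methoxybenzaldehyde; 5 5-(benzyloxy)-2-bromophenol
Product: 7 5-(benzyloxy)-2-{[4-(benzyloxy)-2-bromo-6-methoxyphenyl](hydroxy)methyl}phenol (racemic carbinol), via lithium 5-(benzyloxy)-2-lithiophenoxide 6 (not isolated)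
Conditions: 5 (1.3 equiv), n-BuLi (2.6 equiv), THF, −78 to −20 °C; then 4, −78 to 0 °C; H2O
Reagents that add atoms: none
Why: O–H deprotonation followed by bromine–lithium exchange should give an ortho-lithiophenoxide that adds to the aldehyde much faster than it exchanges with the aryl bromide of 4 (aryllithium 1,2-addition); the new carbinol centre is racemic and is planarised in step 9.

Step 5
Reactants: 7 5-(benzyloxy)-2-{[4-(benzyloxy)-2-bromo-6-methoxyphenyl](hydroxy)methyl}phenol
Product: 8 5-(benzyloxy)-2-{[4-(benzyloxy)-2-bromo-6-methoxyphenyl][(4-methylphenyl)sulfonyl]methyl}phenol (racemic)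
Conditions: p-TolSO2Na (2 equiv), HCO2H, CH2Cl2–H2O, rt
Reagents that add atoms: sodium p-toluenesulfinate, [Na+].[O-]S(=O)c1ccc(C)cc1
Why: mild acid should ionise the doubly donor-stabilised benzhydrol and sulfinate should capture the cation at sulfur (SN1 sulfonylation), giving a storable precursor that releases the ortho-quinone methide under weak base.

Step 6
Reactants: 9 2,3-dihydroxy-4-methoxybenzaldehyde
Product: 10 2,3-bis(benzyloxy)-4-methoxybenzaldehyde
Conditions: BnBr (2.4 equiv), K2CO3, DMF, 60 °C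
Reagents that add atoms: benzyl bromide, BrCc1ccccc1
Why: exhaustive Williamson benzylation masks the catechol as two ethers that fall in the final hydrogenolysis.

Step 7
Reactants: 10 2,3-bis(benzyloxy)-4-methoxybenzaldehyde
Product: 11 2,3-bis(benzyloxy)-4-methoxy-1-(2-methoxyvinyl)benzene (E/Z mixture)
Conditions: Ph3P(CH2OMe)Cl, KOt-Bu, THF, 0 °C to rt
Reagents that add atoms: (methoxymethyl)triphenylphosphonium chloride, [Cl-].COC[P+](c1ccccc1)(c1ccccc1)c1ccccc1
Why: Wittig methoxymethylenation adds the one carbon that becomes C2 of ring B; the alkene geometry is irrelevant because it is lost on hydrolysis.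

Step 8
Reactants: 11 2,3-bis(benzyloxy)-4-methoxy-1-(2-methoxyvinyl)benzene
Product: 12 2-[2,3-bis(benzyloxy)-4-methoxyphenyl]acetaldehyde
Conditions: 2 M aq. HCl, THF, 40 °C; used without storage
Reagents that add atoms: water, O
Why: acid hydrolysis of the enol ether (C-protonation, hydration, loss of methanol) should give the arylacetaldehyde while the benzyl ethers stay intact.

Step 9
Reactants: 8 the sulfone of step 5; 12 2-[2,3-bis(benzyloxy)-4-methoxyphenyl]acetaldehyde
Product: 15 (3R,4S)-7-(benzyloxy)-4-[4-(benzyloxy)-2-bromo-6-methoxyphenyl]-3-[2,3-bis(benzyloxy)-4-methoxyphenyl]chroman-2-ol (lactol; C2 anomers), via ortho-quinone methide 13 (not isolated), via catalyst-bound enamine 14 (not isolated)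
Conditions: 12 (2 equiv), (R)-2-[diphenyl(trimethylsilyloxy)methyl]pyrrolidine (20 mol %), Na2CO3 (aq.), CH2Cl2, rt
Reagents that add atoms: water, O (aminal hydrolysis returns the oxygen that left on enamine formation)
Why: base-triggered loss of sulfinate from 8 should give quinone methide 13, to which the (E)-enamine 14 adds through the face left open by the CPh2(OTMS) group (C3 = R) in an open Michael-type transition state that places the two aryl groups trans (C4 = S), after which the phenoxide closes the lactol (aminocatalytic oxa-[4+2] annulation of ortho-quinone methides with aldehydes).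

Step 10
Reactants: 15 the lactol of step 9
Product: 16 (3R,4S)-7-(benzyloxy)-4-[4-(benzyloxy)-2-bromo-6-methoxyphenyl]-3-[2,3-bis(benzyloxy)-4-methoxyphenyl]chromane
Conditions: Et3SiH (3 equiv), BF3·OEt2 (2 equiv), CH2Cl2, −78 to −20 °C
Reagents that add atoms: none
Why: ionic hydrogenation (BF3 ionises the anomeric hydroxyl, Et3SiH reduces the aryl oxocarbenium ion) should remove the C2 oxygen with the O1–C2 bond intact, and any reversible loss of H3 should be corrected by the fixed C4 aryl group, which favours return to the trans arrangement.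

Step 11
Reactants: 16 the aryl bromide of step 10; 17 (E)-2-(2-ethoxyvinyl)-4,4,5,5-tetramethyl-1,3,2-dioxaborolane
Product: 18 (3R,4S)-7-(benzyloxy)-4-{4-(benzyloxy)-2-[(E)-2-ethoxyvinyl]-6-methoxyphenyl}-3-[2,3-bis(benzyloxy)-4-methoxyphenyl]chromane
Conditions: 17 (1.5 equiv), Pd(OAc)2 (5 mol %), SPhos (10 mol %), K3PO4, dioxane–H2O, 80 °C
Reagents that add atoms: none
Why: Suzuki–Miyaura coupling of a mono-ortho-substituted aryl bromide with an alkenyl boronate under a bulky biaryl phosphine should install, as a masked aldehyde, the two carbons that become C3 and C2 of ring E.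

Step 12
Reactants: 18 the aryl enol ether of step 11
Product: 19 2-{5-(benzyloxy)-2-[(3R,4S)-7-(benzyloxy)-3-(2,3-bis(benzyloxy)-4-methoxyphenyl)chroman-4-yl]-3-methoxyphenyl}acetaldehyde
Conditions: 2 M aq. HCl, THF, rt; used at once
Reagents that add atoms: water, O
Why: enol ether hydrolysis should unmask the arylacetaldehyde without touching the two stereocentres of unit 1, neither of which is enolisable.

Step 13
Reactants: 20 4-(benzyloxy)-2-hydroxybenzaldehyde
Product: 21 5-(benzyloxy)-2-(hydroxymethyl)phenol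
Conditions: NaBH4, MeOH, 0 °C
Reagents that add atoms: none
Why: borohydride reduction of the aldehyde gives the ortho-hydroxybenzyl alcohol that carries ring F, O1 and C4 of unit 2.

Step 14
Reactants: 21 5-(benzyloxy)-2-(hydroxymethyl)phenol
Product: 22 5-(benzyloxy)-2-{[(4-methylphenyl)sulfonyl]methyl}phenol
Conditions: p-TolSO2Na (2 equiv), HCO2H, CH2Cl2–H2O, rt
Reagents that add atoms: sodium p-toluenesulfinate, [Na+].[O-]S(=O)c1ccc(C)cc1
Why: the para-benzyloxy group should let the benzylic alcohol ionise under mild acid so that sulfinate is installed (SN1 sulfonylation), giving a stable source of the otherwise fleeting unsubstituted quinone methide.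

Step 15
Reactants: 19 the arylacetaldehyde of step 12; 22 5-(benzyloxy)-2-{[(4-methylphenyl)sulfonyl]methyl}phenol
Product: 25 (3R)-7-(benzyloxy)-3-{5-(benzyloxy)-2-[(3R,4S)-7-(benzyloxy)-3-(2,3-bis(benzyloxy)-4-methoxyphenyl)chroman-4-yl]-3-methoxyphenyl}chroman-2-ol (lactol; C2 anomers), via ortho-quinone methide 23 (not isolated), via catalyst-bound enamine 24 (not isolated)
Conditions: 22 (1.5 equiv, in portions), (R)-2-[diphenyl(trimethylsilyloxy)methyl]pyrrolidine (20 mol %), Na2CO3 (aq.), CH2Cl2, 0 °C to rt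
Reagents that add atoms: water, O (aminal hydrolysis returns the oxygen that left on enamine formation)
Why: Carbonate deprotonates the phenol of 22 and the phenoxide expels sulfinate to give quinone methide 23, while 19 condenses with the amine to the (E)-enamine 24; the aryl-bearing enamine carbon adds to the exocyclic CH2 of 23 (C3–C4 bond), the phenoxide so formed closes on the iminium carbon (O1–C2 bond), and hydrolysis of the N,O-aminal gives lactol 25 and returns the catalyst. The closest known reaction type is the enamine-catalysed inverse-electron-demand oxa-[4+2] annulation of in-situ ortho-quinone methides with enolisable aldehydes to 3-substituted chroman-2-ols. Ring E is closed as a formal [4+2], an intermolecular Michael addition followed by 6-exo-trig attack of the phenoxide oxygen on the iminium carbon. C3 is set by the catalyst: the CPh2(OTMS) group blocks one face of the s-trans (E)-enamine, so the methide is attacked from the open face, which for the (R)-catalyst should give 3R (the same sense as in step 9), with only a minor bias expected from the remote centres of unit 1; C2 is uncontrolled and is removed in step 16. The step needs isoflavan rather than flavan regiochemistry, which the enamine polarity secures because the nucleophilic carbon is the one bearing the arene; it also needs cross-reaction to beat quinone methide self-condensation and catalyst N-alkylation, which slow release of 23 from the sulfone and the reversibility of N-adducts should secure, and immediate lactol closure should protect the alpha-aryl centre from enolisation.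

Step 16
Reactants: 25 the lactol of step 15
Product: 26 (3R,4S)-7-(benzyloxy)-4-{4-(benzyloxy)-2-[(3R)-7-(benzyloxy)chroman-3-yl]-6-methoxyphenyl}-3-[2,3-bis(benzyloxy)-4-methoxyphenyl]chromane
Conditions: Et3SiH (3 equiv), BF3·OEt2 (2 equiv), CH2Cl2, −78 to −40 °C
Reagents that add atoms: none
Why: ionic hydrogenation of the lactol should turn C2 into the ring CH2 while keeping the O1–C2 bond, and at low temperature hydride capture of the oxocarbenium ion should outrun loss of the benzylic H3, so C3 keeps its configuration.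

Step 17
Reactants: 26 the pentabenzyl ether of step 16
Product: 27 (3R,4S)-3-(2,3-dihydroxy-4-methoxyphenyl)-4-{4-hydroxy-2-[(3R)-7-hydroxychroman-3-yl]-6-methoxyphenyl}chroman-7-ol (CNP0227211.1)
Conditions: H2 (1 atm), 10% Pd/C, EtOAc–MeOH, rt
Reagents that add atoms: none
Why: hydrogenolysis should cleave all five aryl benzyl ethers and leave the methyl ethers, the chroman C–O bonds (none benzylic) and the three stereocentres untouched.

Compound list
1 | 2-bromo-4,6-dimethoxybenzaldehyde | COc1cc(OC)c(C=O)c(Br)c1 | starting material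
2 | 2-bromo-4,6-dihydroxybenzaldehyde | Oc1cc(O)c(C=O)c(Br)c1 | intermediate
3 | 4-(benzyloxy)-2-bromo-6-hydroxybenzaldehyde | O=Cc1c(O)cc(OCc2ccccc2)cc1Br | intermediate
4 | 4-(benzyloxy)-2-bromo-6-methoxybenzaldehyde | COc1cc(OCc2ccccc2)cc(Br)c1C=O | intermediate
5 | 5-(benzyloxy)-2-bromophenol | Oc1cc(OCc2ccccc2)ccc1Br | starting material
6 | lithium 5-(benzyloxy)-2-lithiophenoxide | [Li]Oc1cc(OCc2ccccc2)ccc1[Li] | intermediate
7 | 5-(benzyloxy)-2-{[4-(benzyloxy)-2-bromo-6-methoxyphenyl](hydroxy)methyl}phenol, racemic | COc1cc(OCc2ccccc2)cc(Br)c1C(O)c1ccc(OCc2ccccc2)cc1O | intermediate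
8 | 5-(benzyloxy)-2-{[4-(benzyloxy)-2-bromo-6-methoxyphenyl][(4-methylphenyl)sulfonyl]methyl}phenol, racemic | COc1cc(OCc2ccccc2)cc(Br)c1C(c1ccc(OCc2ccccc2)cc1O)S(=O)(=O)c1ccc(C)cc1 | intermediate
9 | 2,3-dihydroxy-4-methoxybenzaldehyde | COc1ccc(C=O)c(O)c1O | starting material
10 | 2,3-bis(benzyloxy)-4-methoxybenzaldehyde | COc1ccc(C=O)c(OCc2ccccc2)c1OCc1ccccc1 | intermediate
11 | 2,3-bis(benzyloxy)-4-methoxy-1-(2-methoxyvinyl)benzene, E/Z mixture | COC=Cc1ccc(OC)c(OCc2ccccc2)c1OCc1ccccc1 | intermediate
12 | 2-[2,3-bis(benzyloxy)-4-methoxyphenyl]acetaldehyde | O=CCc1ccc(OC)c(OCc2ccccc2)c1OCc1ccccc1 | intermediate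
13 | 3-(benzyloxy)-6-{[4-(benzyloxy)-2-bromo-6-methoxyphenyl]methylidene}cyclohexa-2,4-dien-1-one (ortho-quinone methide of ring A) | O=C1C=C(OCc2ccccc2)C=CC1=Cc1c(OC)cc(OCc2ccccc2)cc1Br | intermediate
14 | (E)-enamine of 12 with (R)-2-[diphenyl(trimethylsilyloxy)methyl]pyrrolidine | C[Si](C)(C)OC(c1ccccc1)(c1ccccc1)[C@H]1CCCN1/C=C/c1ccc(OC)c(OCc2ccccc2)c1OCc1ccccc1 | intermediate
15 | (3R,4S)-7-(benzyloxy)-4-[4-(benzyloxy)-2-bromo-6-methoxyphenyl]-3-[2,3-bis(benzyloxy)-4-methoxyphenyl]chroman-2-ol, C2 anomers | COc1ccc([C@@H]2C(O)Oc3cc(OCc4ccccc4)ccc3[C@H]2c2c(OC)cc(OCc3ccccc3)cc2Br)c(OCc2ccccc2)c1OCc1ccccc1 | intermediate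
16 | (3R,4S)-7-(benzyloxy)-4-[4-(benzyloxy)-2-bromo-6-methoxyphenyl]-3-[2,3-bis(benzyloxy)-4-methoxyphenyl]chromane | COc1ccc([C@@H]2COc3cc(OCc4ccccc4)ccc3[C@H]2c2c(OC)cc(OCc3ccccc3)cc2Br)c(OCc2ccccc2)c1OCc1ccccc1 | intermediate
17 | (E)-2-(2-ethoxyvinyl)-4,4,5,5-tetramethyl-1,3,2-dioxaborolane | CCO/C=C/B1OC(C)(C)C(C)(C)O1 | starting material
18 | (3R,4S)-7-(benzyloxy)-4-{4-(benzyloxy)-2-[(E)-2-ethoxyvinyl]-6-methoxyphenyl}-3-[2,3-bis(benzyloxy)-4-methoxyphenyl]chromane | COc1ccc([C@@H]2COc3cc(OCc4ccccc4)ccc3[C@H]2c2c(OC)cc(OCc3ccccc3)cc2/C=C/OCC)c(OCc2ccccc2)c1OCc1ccccc1 | intermediate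
19 | 2-{5-(benzyloxy)-2-[(3R,4S)-7-(benzyloxy)-3-(2,3-bis(benzyloxy)-4-methoxyphenyl)chroman-4-yl]-3-methoxyphenyl}acetaldehyde | COc1ccc([C@@H]2COc3cc(OCc4ccccc4)ccc3[C@H]2c2c(OC)cc(OCc3ccccc3)cc2CC=O)c(OCc2ccccc2)c1OCc1ccccc1 | intermediate
20 | 4-(benzyloxy)-2-hydroxybenzaldehyde | O=Cc1ccc(OCc2ccccc2)cc1O | starting material
21 | 5-(benzyloxy)-2-(hydroxymethyl)phenol | OCc1ccc(OCc2ccccc2)cc1O | intermediate
22 | 5-(benzyloxy)-2-{[(4-methylphenyl)sulfonyl]methyl}phenol | Cc1ccc(cc1)S(=O)(=O)Cc1ccc(OCc2ccccc2)cc1O | intermediate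
23 | 3-(benzyloxy)-6-methylidenecyclohexa-2,4-dien-1-one (ortho-quinone methide of ring F) | C=C1C=CC(OCc2ccccc2)=CC1=O | intermediate
24 | (E)-enamine of 19 with (R)-2-[diphenyl(trimethylsilyloxy)methyl]pyrrolidine | COc1ccc([C@@H]2COc3cc(OCc4ccccc4)ccc3[C@H]2c2c(OC)cc(OCc3ccccc3)cc2/C=C/N2CCC[C@@H]2C(O[Si](C)(C)C)(c2ccccc2)c2ccccc2)c(OCc2ccccc2)c1OCc1ccccc1 | intermediate
25 | (3R)-7-(benzyloxy)-3-{5-(benzyloxy)-2-[(3R,4S)-7-(benzyloxy)-3-(2,3-bis(benzyloxy)-4-methoxyphenyl)chroman-4-yl]-3-methoxyphenyl}chroman-2-ol, C2 anomers | COc1ccc([C@@H]2COc3cc(OCc4ccccc4)ccc3[C@H]2c2c(OC)cc(OCc3ccccc3)cc2[C@@H]2C(O)Oc3cc(OCc4ccccc4)ccc3C2)c(OCc2ccccc2)c1OCc1ccccc1 | intermediate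
26 | (3R,4S)-7-(benzyloxy)-4-{4-(benzyloxy)-2-[(3R)-7-(benzyloxy)chroman-3-yl]-6-methoxyphenyl}-3-[2,3-bis(benzyloxy)-4-methoxyphenyl]chromane | COc1ccc([C@@H]2COc3cc(OCc4ccccc4)ccc3[C@H]2c2c(OC)cc(OCc3ccccc3)cc2[C@@H]2COc3cc(OCc4ccccc4)ccc3C2)c(OCc2ccccc2)c1OCc1ccccc1 | intermediate
27 | (3R,4S)-3-(2,3-dihydroxy-4-methoxyphenyl)-4-{4-hydroxy-2-[(3R)-7-hydroxychroman-3-yl]-6-methoxyphenyl}chroman-7-ol | COc1ccc([C@@H]2COc3cc(O)ccc3[C@H]2c2c(OC)cc(O)cc2[C@@H]2COc3cc(O)ccc3C2)c(O)c1O | target

Total step count: 17. Longest linear sequence: 12 steps (steps 1, 2, 3, 4, 5, 9, 10, 11, 12, 15, 16, 17).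

Steps most likely to fail

Step 9. The methide carbon carries an arene with bromine and methoxy in both ortho positions, so carbon–carbon bond formation there may be slow. The quinone methide could then revert or dimerise, and facial and trans/cis control could erode. The fallback makes the crowded C4 centre by an intramolecular ring closure and hands C3 to an auxiliary. It sets out from 12 and 4. Oxidation of 12 with NaClO2/NaH2PO4/2-methyl-2-butene gives 2-[2,3-bis(benzyloxy)-4-methoxyphenyl]acetic acid F1. Mixed-anhydride acylation (PivCl, Et3N, then lithiated (S)-4-benzyloxazolidin-2-one) gives (S)-4-benzyl-3-{[2,3-bis(benzyloxy)-4-methoxyphenyl]acetyl}oxazolidin-2-one F2. An Evans syn-aldol reaction (Bu2BOTf, i-Pr2NEt) with 4 gives the (2S,3S)-3-hydroxy-3-aryl-2-aryl-propanoyl imide F3, whose alpha-centre has the arrangement needed for C3 = R. LiBH4 removes the auxiliary to give (1S,2R)-1-[4-(benzyloxy)-2-bromo-6-methoxyphenyl]-2-[2,3-bis(benzyloxy)-4-methoxyphenyl]propane-1,3-diol F4. Mitsunobu etherification (PPh3, DIAD) of the primary hydroxyl with 3-(benzyloxy)phenol gives (1S,2R)-3-[3-(benzyloxy)phenoxy]-1-[4-(benzyloxy)-2-bromo-6-methoxyphenyl]-2-[2,3-bis(benzyloxy)-4-methoxyphenyl]propan-1-ol F5. BF3·OEt2 at −40 °C then ionises the benzylic alcohol and the resorcinol ring should close the pyran by Friedel–Crafts alkylation para to its benzyloxy group and anti to the C3 aryl group. This comes back to the route at 16.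

Step 15. Self-condensation of the unsubstituted quinone methide and alkylation of the catalyst nitrogen may outrun the enamine addition of the encumbered aldehyde, or catalyst and substrate may oppose each other in facial selectivity. The fallback replaces the enamine by a neutral 2π partner and sets out from 18 (step 12 is skipped) and 21. Gentle heating in toluene, optionally with a chiral phosphoric acid (TRIP), should release the quinone methide from 21 and let the enol ether of 18 add in an inverse-electron-demand hetero-Diels–Alder reaction. This gives (3R)-7-(benzyloxy)-3-{5-(benzyloxy)-2-[(3R,4S)-7-(benzyloxy)-3-(2,3-bis(benzyloxy)-4-methoxyphenyl)chroman-4-yl]-3-methoxyphenyl}-2-ethoxychromane F6. Its C3 epimer is a diastereomer here and can be removed by chromatography. The conditions of step 16 then remove the ethoxy group, and the route is rejoined at 26.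

Step 16. The configuration at C3 may be lost through reversible deprotonation of the aryl oxocarbenium ion, or the acid may cleave the electron-rich C4–aryl bond of unit 1. The fallback avoids cationic intermediates and sets out from 25. NaBH4 in EtOH at 0 °C reduces the open hydroxy-aldehyde tautomer to 5-(benzyloxy)-2-[(2R)-2-{5-(benzyloxy)-2-[(3R,4S)-7-(benzyloxy)-3-(2,3-bis(benzyloxy)-4-methoxyphenyl)chroman-4-yl]-3-methoxyphenyl}-3-hydroxypropyl]phenol F7. Mitsunobu cyclisation (PPh3, DIAD, THF) then closes the O1–C2 bond again under neutral conditions and returns to the route at 26.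

Further compounds
F1 | step 9 | 2-[2,3-bis(benzyloxy)-4-methoxyphenyl]acetic acid | OC(=O)Cc1ccc(OC)c(OCc2ccccc2)c1OCc1ccccc1
F2 | step 9 | (S)-4-benzyl-3-{[2,3-bis(benzyloxy)-4-methoxyphenyl]acetyl}oxazolidin-2-one | O=C(Cc1ccc(OC)c(OCc2ccccc2)c1OCc1ccccc1)N1[C@@H](Cc2ccccc2)COC1=O
F3 | step 9 | (S)-4-benzyl-3-{(2S,3S)-3-[4-(benzyloxy)-2-bromo-6-methoxyphenyl]-2-[2,3-bis(benzyloxy)-4-methoxyphenyl]-3-hydroxypropanoyl}oxazolidin-2-one | COc1ccc([C@@H]([C@H](O)c2c(OC)cc(OCc3ccccc3)cc2Br)C(=O)N2[C@@H](Cc3ccccc3)COC2=O)c(OCc2ccccc2)c1OCc1ccccc1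
F4 | step 9 | (1S,2R)-1-[4-(benzyloxy)-2-bromo-6-methoxyphenyl]-2-[2,3-bis(benzyloxy)-4-methoxyphenyl]propane-1,3-diol | COc1ccc([C@@H]([C@H](O)c2c(OC)cc(OCc3ccccc3)cc2Br)CO)c(OCc2ccccc2)c1OCc1ccccc1
F5 | step 9 | (1S,2R)-3-[3-(benzyloxy)phenoxy]-1-[4-(benzyloxy)-2-bromo-6-methoxyphenyl]-2-[2,3-bis(benzyloxy)-4-methoxyphenyl]propan-1-ol | COc1ccc([C@@H]([C@H](O)c2c(OC)cc(OCc3ccccc3)cc2Br)COc2cccc(OCc3ccccc3)c2)c(OCc2ccccc2)c1OCc1ccccc1
F6 | step 15 | (3R)-7-(benzyloxy)-3-{5-(benzyloxy)-2-[(3R,4S)-7-(benzyloxy)-3-(2,3-bis(benzyloxy)-4-methoxyphenyl)chroman-4-yl]-3-methoxyphenyl}-2-ethoxychromane, C2 anomers | COc1ccc([C@@H]2COc3cc(OCc4ccccc4)ccc3[C@H]2c2c(OC)cc(OCc3ccccc3)cc2[C@@H]2C(OCC)Oc3cc(OCc4ccccc4)ccc3C2)c(OCc2ccccc2)c1OCc1ccccc1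
F7 | step 16 | 5-(benzyloxy)-2-[(2R)-2-{5-(benzyloxy)-2-[(3R,4S)-7-(benzyloxy)-3-(2,3-bis(benzyloxy)-4-methoxyphenyl)chroman-4-yl]-3-methoxyphenyl}-3-hydroxypropyl]phenol | COc1ccc([C@@H]2COc3cc(OCc4ccccc4)ccc3[C@H]2c2c(OC)cc(OCc3ccccc3)cc2[C@@H](Cc2ccc(OCc3ccccc3)cc2O)CO)c(OCc2ccccc2)c1OCc1ccccc1
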